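**Retrosynthetic overview**
1. The C8 methylene goes on last; before that the key C9–C11 bond and the C9 quaternary centre join a decalin enone (fragment 1) to the finished side-chain acid (fragment 2) in a visible-light decarboxylative radical conjugate addition.
2. Fragment 1: ring A comes from (R)-carvone (γ-hydroxylation sets C1, then the isopropenyl group is excised); a one-pot conjugate addition/aldol sets C10, C5 and C6; ring B is closed by ring-closing metathesis (C8=C9).
3. C4 methylene by carbonyl methylenation, C7 ketone by allylic oxidation, C1 ester from bought (R)-2-methylbutanoic acid.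
4. Fragment 2: L-aspartic acid 4-tert-butyl ester gives C12 (diazotisation with retention); tigloylation, diazoketone homologation and an intramolecular Reformatsky reaction close the hydroxy lactone and set C13.
5. Ring order: ring A (bought) → ring B (metathesis) → lactone ring (made separately, joined in the key step).

Assumption: the target is taken exactly as drawn in the SMILES (trans-decalin; 1β-ester; 6α-OH; 12S; 13S; (R)-2-methylbutanoate); atoms carry clerodane numbers C1–C20, α is the face of the C5 and C9 methyl groups, β the face of H-10; aldehyde 9 is used as the racemate because its stereocentre is destroyed in step 11.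

**Route**

Step 1
Reactants: 1 (R)-carvone
Product: 2 (S)-tert-butyldimethyl{[2-methyl-5-(prop-1-en-2-yl)cyclohexa-1,3-dien-1-yl]oxy}silane
Conditions: t-BuOK, THF, 0 °C; then TBSCl, −78 °C to rt
Reagents that add atoms: tert-butyldimethylsilyl chloride, CC(C)(C)[Si](C)(C)Cl
Why: Thermodynamic γ-deprotonation at ring carbon 4 gives the linearly conjugated dienolate, which the hard silyl chloride traps on oxygen (enol silylation); the carvone stereocentre is not touched.

Step 2
Reactants: 2 linear silyl dienol ether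
Product: 3 (4S,5R)-4-hydroxy-2-methyl-5-(prop-1-en-2-yl)cyclohex-2-en-1-one
Conditions: dimethyldioxirane, acetone/CH2Cl2, −78 °C; then AcOH, THF/H2O
Reagents that add atoms: dimethyldioxirane, CC1(C)OO1
Why: Vinylogous Rubottom oxidation: the distal C3=C4 bond of the dienol ether is epoxidised anti to the neighbouring isopropenyl group and the epoxide opens to the γ-hydroxy enone, which sets the carbinol centre (C1 of the target) trans to the bought stereocentre.

Step 3
Reactants: 3 γ-hydroxy enone
Product: 4 (4S,5R)-4-[(tert-butyldimethylsilyl)oxy]-2-methyl-5-(prop-1-en-2-yl)cyclohex-2-en-1-one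
Conditions: TBSCl, imidazole, DMF, rt
Reagents that add atoms: tert-butyldimethylsilyl chloride, CC(C)(C)[Si](C)(C)Cl
Why: Imidazole-promoted silylation of the secondary allylic alcohol; no stereocentre is affected.

Step 4
Reactants: 4 silyl ether
Product: 6 (R)-4-[(tert-butyldimethylsilyl)oxy]-2-methylcyclohex-2-en-1-one, via methoxy hydroperoxide 5 (not isolated)
Conditions: O3, MeOH, −78 °C; then FeSO4·7H2O, PhSH, −78 °C to rt
Reagents that add atoms: none
Why: Dealkenylative hydrogenation: Criegee ozonolysis of the isopropenyl group in methanol gives the α-methoxy hydroperoxide, ferrous ion turns it into an alkoxy radical that loses methyl acetate by β-scission, and the ring radical takes a hydrogen atom from thiophenol; the silyloxy carbinol is untouched and becomes the only stereocentre.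

Step 5
Reactants: 7 methyl 2-hydroxybut-3-enoate (racemic)
Product: 8 methyl 2-[(tert-butyldimethylsilyl)oxy]but-3-enoate (racemic)
Conditions: TBSCl, imidazole, CH2Cl2, rt
Reagents that add atoms: tert-butyldimethylsilyl chloride, CC(C)(C)[Si](C)(C)Cl
Why: Standard silylation of a secondary alcohol.

Step 6
Reactants: 8 silyloxy ester
Product: 9 2-[(tert-butyldimethylsilyl)oxy]but-3-enal (racemic)
Conditions: i-Bu2AlH (1.05 equiv), CH2Cl2, −78 °C
Reagents that add atoms: none
Why: Partial ester reduction: the aluminium hemiacetal of the α-silyloxy ester is stable at −78 °C and gives the aldehyde on work-up.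

Step 7
Reactants: 6 (R)-4-silyloxy-2-methylcyclohexenone; 9 2-silyloxybut-3-enal
Product: 11 (2S,3R,4R)-4-[(tert-butyldimethylsilyl)oxy]-2-{(1R)-2-[(tert-butyldimethylsilyl)oxy]-1-hydroxybut-3-en-1-yl}-2-methyl-3-(prop-1-en-2-yl)cyclohexan-1-one (C7 epimers), via magnesium enolate 10 (not isolated)
Conditions: CH2=C(CH3)MgBr, CuBr·SMe2 (20 mol %), THF, −78 to −30 °C; then 9, −78 °C; aq NH4Cl
Reagents that add atoms: isopropenylmagnesium bromide, C=C(C)[Mg]Br
Why: Copper-catalysed 1,4-addition occurs anti to the silyloxy group (sets C10), and the magnesium enolate adds to the aldehyde anti to the new isopropenyl group through a closed Zimmerman–Traxler chair (tandem conjugate addition/aldol), which sets the quaternary C5 and, because the enolate methyl is cis to O–Mg, the 6α-carbinol; C7 forms as a mixture that is erased in step 11.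

Step 8
Reactants: 11 aldol adduct
Product: 12 decalin ketone (clerodane numbering): 4-oxo-1β,7ξ-bis[(tert-butyldimethylsilyl)oxy]-6α-hydroxy-5α,9-dimethyl-Δ8-decalin; 10β-H
Conditions: second-generation Grubbs catalyst (H2IMes)(PCy3)Cl2Ru=CHPh (5 mol %), toluene, 80 °C
Reagents that add atoms: none
Why: Ring-closing metathesis of the isopropenyl and vinyl groups, which sit trans-diequatorial on ring A, closes the trans-fused ring B with loss of ethene; no stereocentre changes.

Step 9
Reactants: 12 decalin ketone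
Product: 13 4-methylidene-1β,7ξ-bis[(tert-butyldimethylsilyl)oxy]-5α,9-dimethyl-Δ8-decalin-6α-ol; 10β-H
Conditions: Zn, CH2Br2, TiCl4, THF/CH2Cl2, 0 °C to rt
Reagents that add atoms: dibromomethane, BrCBr
Why: Lombardo–Takai methylenation with the non-basic zinc–titanium carbenoid converts the hindered C4 ketone without retro-aldol cleavage of the β-hydroxy ketone.

Step 10
Reactants: 13 bis-silyl ether
Product: 14 4-methylidene-5α,9-dimethyl-Δ8-decalin-1β,6α,7ξ-triol; 10β-H
Conditions: n-Bu4NF (3 equiv), THF, 0 °C to rt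
Reagents that add atoms: none
Why: Fluoride cleaves both silyl ethers; with no carbonyl group present the triol cannot epimerise.

Step 11
Reactants: 14 triol
Product: 15 1β,6α-dihydroxy-4-methylidene-5α,9-dimethyl-Δ8-decalin-7-one; 10β-H
Conditions: activated MnO2 (20 equiv), CH2Cl2, rt
Reagents that add atoms: none
Why: MnO2 oxidises only the allylic C7 alcohol, which gives the enone and removes the unwanted C7 stereocentre while the saturated C1 and C6 carbinols stay.

Step 12
Reactants: 15 diol enone; 16 (R)-2-methylbutanoic acid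
Product: 17 6α-hydroxy-4-methylidene-5α,9-dimethyl-7-oxo-Δ8-decalin-1β-yl (R)-2-methylbutanoate; 10β-H
Conditions: DCC, DMAP (10 mol %), CH2Cl2, 0 °C
Reagents that add atoms: none
Why: Steglich esterification goes to the C1 hydroxyl because the C6 hydroxyl is neopentylic and hydrogen-bonded to the C7 carbonyl; the acid stereocentre is bought and carbodiimide activation at 0 °C keeps it.

Step 13
Reactants: 18 L-aspartic acid 4-tert-butyl ester
Product: 19 (S)-4-tert-butoxy-2-hydroxy-4-oxobutanoic acid
Conditions: NaNO2, 1 M H2SO4, 0 °C to rt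
Reagents that add atoms: water, O
Why: Diazotisation of the α-amino acid goes with net retention (double inversion through the α-lactone), so the (S) carbinol that becomes C12 is bought with the amino acid.

Step 14
Reactants: 19 hydroxy acid
Product: 20 (S)-4-tert-butoxy-2-{[(E)-2-methylbut-2-enoyl]oxy}-4-oxobutanoic acid
Conditions: tigloyl chloride, pyridine, CH2Cl2, 0 °C; aqueous work-up
Reagents that add atoms: (E)-2-methylbut-2-enoyl chloride, C/C=C(\C)C(Cl)=O
Why: Acyl chloride esterification of the secondary alcohol; no bond to the stereocentre is broken.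

Step 15
Reactants: 20 O-tigloyl acid
Product: 22 tert-butyl (S)-5-diazo-3-{[(E)-2-methylbut-2-enoyl]oxy}-4-oxopentanoate, via acid chloride 21 (not isolated)
Conditions: Me2C=C(Cl)NMe2, CH2Cl2, 0 °C; then Me3SiCHN2, MeCN/THF, 0 °C
Reagents that add atoms: (trimethylsilyl)diazomethane, C[Si](C)(C)C=[N+]=[N-]
Why: Neutral acid chloride formation followed by acylation of the diazoalkane (Arndt–Eistert-type diazoketone synthesis); the absence of base keeps the α-acyloxy stereocentre and the tert-butyl ester intact.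

Step 16
Reactants: 22 diazoketone
Product: 23 tert-butyl (S)-5-(2-bromoacetoxy)-3-{[(E)-2-methylbut-2-enoyl]oxy}-4-oxopentanoate
Conditions: BrCH2CO2H (3 equiv), toluene, 60 °C
Reagents that add atoms: bromoacetic acid, OC(=O)CBr
Why: O–H insertion: the acid protonates the diazoketone and its carboxylate displaces dinitrogen, giving the α-acyloxy ketone without touching C12.

Step 17
Reactants: 23 bromoacetoxy ketone
Product: 24 tert-butyl (S)-3-[(S)-3-hydroxy-5-oxotetrahydrofuran-3-yl]-3-{[(E)-2-methylbut-2-enoyl]oxy}propanoate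
Conditions: SmI2 (2.2 equiv), THF, −78 °C
Reagents that add atoms: none
Why: Intramolecular samarium Reformatsky reaction: the samarium enolate of the bromoacetate closes the five-membered lactone onto the ketone anti to the C12 acyloxy group (polar Felkin–Anh control, the ester oxygen does not chelate), which sets the tertiary carbinol C13 as (S).

Step 18
Reactants: 24 tert-butyl ester
Product: 25 (S)-3-[(S)-3-hydroxy-5-oxotetrahydrofuran-3-yl]-3-{[(E)-2-methylbut-2-enoyl]oxy}propanoic acid
Conditions: CF3CO2H/CH2Cl2 (1:4), 0 °C to rt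
Reagents that add atoms: none
Why: Acidolysis of the tert-butyl ester with loss of isobutene; lactone, tiglate and tertiary alcohol are stable to the acid.

Step 19
Reactants: 25 side-chain acid; 17 decalin enone
Product: 27 8,17-dihydro target (C8 is CH2; full side chain on C9), via N-acyloxyphthalimide 26 (not isolated)
Conditions: N-hydroxyphthalimide, i-PrN=C=N-i-Pr, DMAP (cat.), CH2Cl2, rt; then 17, Hantzsch ester, Ru(bpy)3(PF6)2 (1 mol %), Sc(OTf)3 (30 mol %), CH2Cl2/MeCN, 450 nm LEDs, rt
Reagents that add atoms: none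
Why: Proposed new method: a visible-light decarboxylative Giese addition in which the primary radical released from 26 (one-electron reduction by the photoreduced ruthenium catalyst, loss of CO2) adds to C9 of enone 17 held as a five-membered Sc(OTf)3 chelate of the C7 carbonyl and C6 hydroxyl, the chelate lowering the LUMO and holding the α-keto radical until it is reduced and protonated at C8; approach on the β face, away from the axial C5 methyl that is 1,3-diaxial to the α trajectory, puts C11 equatorial and sets the quaternary C9; the closest known reaction types are photoredox Giese additions of redox-active esters and Lewis-acid-accelerated radical conjugate additions to chelating enones, neither shown for a primary radical closing a quaternary centre on a β,β-disubstituted α′-hydroxy cyclohexenone.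

Step 20
Reactants: 27 saturated C8 ketone
Product: 30 CNP0231308.2, via silyl enol ether 28 (not isolated), via Mannich base 29 (not isolated)
Conditions: Me3SiOTf, Et3N, CH2Cl2, −78 to 0 °C; CH2=NMe2+ I−, rt; MeI, then aq NaHCO3; citric acid, MeOH
Reagents that add atoms: N,N-dimethylmethyleneiminium iodide, C=[N+](C)C.[I-]
Why: Eschenmoser methylenation: soft enolisation goes towards C8 (the C6 side would give a tetrasubstituted bis-silyloxy alkene), the silyl enol ether undergoes a Mannich reaction and the quaternised amine is eliminated to the C8 methylene; no stereocentre is formed and the transient silyl ethers fall off on acidic work-up.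

**Compound list**

1 | (R)-carvone, (5R)-2-methyl-5-(prop-1-en-2-yl)cyclohex-2-en-1-one | O=C1C(C)=CC[C@@H](C(C)=C)C1 | starting material
2 | (S)-tert-butyldimethyl{[2-methyl-5-(prop-1-en-2-yl)cyclohexa-1,3-dien-1-yl]oxy}silane | C1(O[Si](C)(C)C(C)(C)C)=C(C)C=C[C@@H](C(C)=C)C1 | intermediate
3 | (4S,5R)-4-hydroxy-2-methyl-5-(prop-1-en-2-yl)cyclohex-2-en-1-one | O=C1C(C)=C[C@H](O)[C@@H](C(C)=C)C1 | intermediate
4 | (4S,5R)-4-[(tert-butyldimethylsilyl)oxy]-2-methyl-5-(prop-1-en-2-yl)cyclohex-2-en-1-one | O=C1C(C)=C[C@H](O[Si](C)(C)C(C)(C)C)[C@@H](C(C)=C)C1 | intermediate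
5 | 5-(1-hydroperoxy-1-methoxyethyl) analogue of 4 (ring stereocentres as in 4; both epimers at the peroxy carbon) | O=C1C(C)=C[C@H](O[Si](C)(C)C(C)(C)C)[C@@H](C(C)(OC)OO)C1 | intermediate
6 | (R)-4-[(tert-butyldimethylsilyl)oxy]-2-methylcyclohex-2-en-1-one | O=C1C(C)=C[C@H](O[Si](C)(C)C(C)(C)C)CC1 | intermediate
7 | methyl 2-hydroxybut-3-enoate (racemic) | C=CC(O)C(=O)OC | starting material
8 | methyl 2-[(tert-butyldimethylsilyl)oxy]but-3-enoate (racemic) | C=CC(O[Si](C)(C)C(C)(C)C)C(=O)OC | intermediate
9 | 2-[(tert-butyldimethylsilyl)oxy]but-3-enal (racemic) | C=CC(O[Si](C)(C)C(C)(C)C)C=O | intermediate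
10 | bromomagnesium enolate of 3,4-trans-(4R)-4-[(tert-butyldimethylsilyl)oxy]-2-methyl-3-(prop-1-en-2-yl)cyclohexan-1-one | C1(O[Mg]Br)=C(C)[C@@H](C(C)=C)[C@H](O[Si](C)(C)C(C)(C)C)CC1 | intermediate
11 | (2S,3R,4R)-4-[(tert-butyldimethylsilyl)oxy]-2-{(1R)-2-[(tert-butyldimethylsilyl)oxy]-1-hydroxybut-3-en-1-yl}-2-methyl-3-(prop-1-en-2-yl)cyclohexan-1-one (C7 epimers) | O=C1CC[C@@H](O[Si](C)(C)C(C)(C)C)[C@H](C(C)=C)[C@@]1(C)[C@@H](O)C(O[Si](C)(C)C(C)(C)C)C=C | intermediate
12 | 4-oxo-1β,7ξ-bis[(tert-butyldimethylsilyl)oxy]-6α-hydroxy-5α,9-dimethyl-Δ8-decalin, 10β-H (clerodane numbering) | O=C1CC[C@@H](O[Si](C)(C)C(C)(C)C)[C@H]2[C@@]1(C)[C@@H](O)C(O[Si](C)(C)C(C)(C)C)C=C2C | intermediate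
13 | 4-methylidene analogue of 12 | C=C1CC[C@@H](O[Si](C)(C)C(C)(C)C)[C@H]2[C@@]1(C)[C@@H](O)C(O[Si](C)(C)C(C)(C)C)C=C2C | intermediate
14 | 4-methylidene-5α,9-dimethyl-Δ8-decalin-1β,6α,7ξ-triol, 10β-H | C=C1CC[C@@H](O)[C@H]2[C@@]1(C)[C@@H](O)C(O)C=C2C | intermediate
15 | 1β,6α-dihydroxy-4-methylidene-5α,9-dimethyl-Δ8-decalin-7-one, 10β-H | C=C1CC[C@@H](O)[C@H]2[C@@]1(C)[C@@H](O)C(=O)C=C2C | intermediate
16 | (R)-2-methylbutanoic acid | OC(=O)[C@H](C)CC | starting material
17 | 6α-hydroxy-4-methylidene-5α,9-dimethyl-7-oxo-Δ8-decalin-1β-yl (R)-2-methylbutanoate, 10β-H (fragment 1) | C=C1CC[C@@H](OC(=O)[C@H](C)CC)[C@H]2[C@@]1(C)[C@@H](O)C(=O)C=C2C | intermediate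
18 | L-aspartic acid 4-tert-butyl ester | N[C@@H](CC(=O)OC(C)(C)C)C(=O)O | starting material
19 | (S)-4-tert-butoxy-2-hydroxy-4-oxobutanoic acid | CC(C)(C)OC(=O)C[C@H](O)C(=O)O | intermediate
20 | (S)-4-tert-butoxy-2-{[(E)-2-methylbut-2-enoyl]oxy}-4-oxobutanoic acid | CC(C)(C)OC(=O)C[C@H](OC(=O)/C(C)=C/C)C(=O)O | intermediate
21 | acid chloride of 20 | CC(C)(C)OC(=O)C[C@H](OC(=O)/C(C)=C/C)C(Cl)=O | intermediate
22 | tert-butyl (S)-5-diazo-3-{[(E)-2-methylbut-2-enoyl]oxy}-4-oxopentanoate | CC(C)(C)OC(=O)C[C@H](OC(=O)/C(C)=C/C)C(=O)C=[N+]=[N-] | intermediate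
23 | tert-butyl (S)-5-(2-bromoacetoxy)-3-{[(E)-2-methylbut-2-enoyl]oxy}-4-oxopentanoate | CC(C)(C)OC(=O)C[C@H](OC(=O)/C(C)=C/C)C(=O)COC(=O)CBr | intermediate
24 | tert-butyl (S)-3-[(S)-3-hydroxy-5-oxotetrahydrofuran-3-yl]-3-{[(E)-2-methylbut-2-enoyl]oxy}propanoate | CC(C)(C)OC(=O)C[C@H](OC(=O)/C(C)=C/C)[C@@]1(O)COC(=O)C1 | intermediate
25 | (S)-3-[(S)-3-hydroxy-5-oxotetrahydrofuran-3-yl]-3-{[(E)-2-methylbut-2-enoyl]oxy}propanoic acid (fragment 2) | OC(=O)C[C@H](OC(=O)/C(C)=C/C)[C@@]1(O)COC(=O)C1 | intermediate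
26 | 1,3-dioxoisoindolin-2-yl ester of 25 | O=C(C[C@H](OC(=O)/C(C)=C/C)[C@@]1(O)COC(=O)C1)ON1C(=O)c2ccccc2C1=O | intermediate
27 | 8,17-dihydro target (C8 = CH2) | C=C1CC[C@@H](OC(=O)[C@H](C)CC)[C@H]2[C@@]1(C)[C@@H](O)C(=O)C[C@]2(C)C[C@H](OC(=O)/C(C)=C/C)[C@@]1(O)COC(=O)C1 | intermediate
28 | C7 trimethylsilyl enol ether (C7=C8) of 27 with 6-O- and 13-O-trimethylsilyl groups | C=C1CC[C@@H](OC(=O)[C@H](C)CC)[C@H]2[C@@]1(C)[C@@H](O[Si](C)(C)C)C(O[Si](C)(C)C)=C[C@]2(C)C[C@H](OC(=O)/C(C)=C/C)[C@@]1(O[Si](C)(C)C)COC(=O)C1 | intermediate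
29 | 8-[(dimethylamino)methyl] ketone, 6-O,13-O-bis(trimethylsilyl) (C8 epimers) | C=C1CC[C@@H](OC(=O)[C@H](C)CC)[C@H]2[C@@]1(C)[C@@H](O[Si](C)(C)C)C(=O)C(CN(C)C)[C@]2(C)C[C@H](OC(=O)/C(C)=C/C)[C@@]1(O[Si](C)(C)C)COC(=O)C1 | intermediate
30 | CNP0231308.2 (1R,5R,6R,9R,10R,12S,13S) | C=C1CC[C@@H](OC(=O)[C@H](C)CC)[C@H]2[C@@]1(C)[C@@H](O)C(=O)C(=C)[C@]2(C)C[C@H](OC(=O)/C(C)=C/C)[C@@]1(O)COC(=O)C1 | target

**Totals**
Total step count: 20 (steps 1–12 fragment 1, including 2 steps for aldehyde 9; steps 13–18 fragment 2; steps 19–20 union and finish).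
Longest linear sequence: 12 steps (1–4, 7–12, 19, 20) from (R)-carvone.

**Three steps most likely to fail**

Step 19 (the new step). Radical addition to a β,β-disubstituted enone whose α face carries a 1,3-diaxial methyl is slow, so premature reduction of the primary radical by the Hantzsch ester may win. The fallback sets out from 25 and 17 and comes back at 27, using known thermal chemistry. Acid 25 is converted with 2-mercaptopyridine N-oxide and DCC into the 2-thioxopyridin-1(2H)-yl ester of 25 F4. Irradiation with CHI3 (Barton decarboxylative iodination) gives (1R)-1-[(3S)-3-hydroxy-5-oxooxolan-3-yl]-2-iodoethyl (E)-2-methylbut-2-enoate F5. A nickel-catalysed reductive conjugate addition of F5 to 17 [NiCl2(dme), 2,9-dimethyl-1,10-phenanthroline, Mn powder, Et3SiCl, DMF, 40 °C], a thermal reaction known to build quaternary centres on β,β-disubstituted enones through a silyloxy-allylnickel species, gives the triethylsilyl enol ether of 27 F6. Mild acid hydrolysis of F6 returns 27.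

Step 1. Silylation may give the cross-conjugated dienol ether (deprotonation at ring carbon 6) instead of the linear one, which would lead to α′- and not γ-hydroxylation. The fallback sets out from 1 and comes back at 3, replacing steps 1 and 2. Carvone 1 is condensed with pyrrolidine (MeOH, molecular sieves, rt) to the linear dienamine 1-[(5S)-2-methyl-5-(prop-1-en-2-yl)cyclohexa-1,3-dien-1-yl]pyrrolidine F1, the thermodynamic isomer as with steroidal enones. γ-Selective oxygenation with O2 at −40 °C and hydrolysis of the iminium ion (aq AcOH) give (4S,5R)-4-hydroperoxy-2-methyl-5-(prop-1-en-2-yl)cyclohex-2-en-1-one F2, again anti to the isopropenyl group. Reduction of F2 with Me2S gives 3.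

Step 7. The tetrasubstituted magnesium enolate may add poorly to the enolisable aldehyde in the presence of copper and magnesium salts, or with low control at C5 and C6. The fallback sets out from 6 and 9 and comes back at 11. Enone 6 is treated with CH2=C(CH3)MgBr, CuBr·SMe2 (cat.) and Me3SiCl, and the trimethylsilyl enol ether tert-butyldimethyl{[(1R,2R)-3-methyl-2-(prop-1-en-2-yl)-4-[(trimethylsilyl)oxy]cyclohex-3-en-1-yl]oxy}silane F3 is isolated. MeLi (THF, 0 °C) then releases the salt-free lithium enolate, ZnCl2 gives the zinc enolate, and 9 is added at −78 °C to give 11 through the same chair transition state.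

Further compounds
F1 | step 1 | 1-[(5S)-2-methyl-5-(prop-1-en-2-yl)cyclohexa-1,3-dien-1-yl]pyrrolidine | C1(N2CCCC2)=C(C)C=C[C@@H](C(C)=C)C1
F2 | step 1 | (4S,5R)-4-hydroperoxy-2-methyl-5-(prop-1-en-2-yl)cyclohex-2-en-1-one | O=C1C(C)=C[C@H](OO)[C@@H](C(C)=C)C1
F3 | step 7 | tert-butyldimethyl{[(1R,2R)-3-methyl-2-(prop-1-en-2-yl)-4-[(trimethylsilyl)oxy]cyclohex-3-en-1-yl]oxy}silane | C1(O[Si](C)(C)C)=C(C)[C@@H](C(C)=C)[C@H](O[Si](C)(C)C(C)(C)C)CC1
F4 | step 19 | 2-thioxopyridin-1(2H)-yl ester of 25 | S=C1C=CC=CN1OC(=O)C[C@H](OC(=O)/C(C)=C/C)[C@@]1(O)COC(=O)C1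
F5 | step 19 | (1R)-1-[(3S)-3-hydroxy-5-oxooxolan-3-yl]-2-iodoethyl (E)-2-methylbut-2-enoate | IC[C@H](OC(=O)/C(C)=C/C)[C@@]1(O)COC(=O)C1
F6 | step 19 | triethylsilyl enol ether (C7=C8) of 27 | C=C1CC[C@@H](OC(=O)[C@H](C)CC)[C@H]2[C@@]1(C)[C@@H](O)C(O[Si](CC)(CC)CC)=C[C@]2(C)C[C@H](OC(=O)/C(C)=C/C)[C@@]1(O)COC(=O)C1
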